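**Plan**
- Cuts, in retrosynthetic order: the three O–CH3 bonds; the ring C C2–O(ring D) ether, which is the ring-closing bond, with the ring B–ring C bridge raised to a 1,2-diketone; the ring B C–O(ring A) ether; the ring C aryl–bridge bond (alkyne stage); the CH2–CH2 bridge between rings A and D (as C=C).
- Forward: 3-fluoroveratrole → iodide → diarylalkyne → difluoro diketone (rings B and C). Separately, Wittig reaction and hydrogenation give the ring A–ring D bibenzyl with only the ring A phenol free.
- SNAr at the para-fluorine joins the halves, acid frees the ring D phenol, and SNAr at the ortho-fluorine closes the 18-membered ring, the only ring formed. Wolff–Kishner reduction and BBr3 finish.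
- Enabling feature: in ring C the ether carbon C2 is ortho to C1, which carries the two-carbon bridge to ring B, and in ring B the ether carbon is para to the other bridge carbon. As a 1,2-diketone the bridge has no α-hydrogen, activates both ether carbons for fluoride displacement, and is afterwards reduced to CH2–CH2.
- Stereochemistry: the target has no stereocentre and no stable atropisomer, so nothing has to be set.

Key step: step 10

Remark: kinetic lithiation of 3-fluoroveratrole in THF is assumed to occur at the ring position next to fluorine, and the alkyne, the benzylic alcohol and 3-hydroxybenzaldehyde are taken as purchased.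

Step 1
Reactants: 1 1-fluoro-2,3-dimethoxybenzene (3-fluoroveratrole)
Product: 3 2-fluoro-1-iodo-3,4-dimethoxybenzene, via aryllithium 2 (not isolated)
Conditions: n-BuLi, THF, −78 °C; then I2, THF, −78 °C → rt
Reagents that add atoms: iodine (I2), II
Why: Directed ortho-lithiation in THF removes the most acidic ring hydrogen, the one next to fluorine, and the aryllithium, kept at −78 °C so that it does not lose LiF to an aryne, is trapped by iodine at the carbon that will later carry the bridge.

Step 2
Reactants: 3 2-fluoro-1-iodo-3,4-dimethoxybenzene; 4 1-ethynyl-4-fluorobenzene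
Product: 5 2-fluoro-1-[(4-fluorophenyl)ethynyl]-3,4-dimethoxybenzene
Conditions: PdCl2(PPh3)2 (2 mol %), CuI (4 mol %), Et3N, THF, 50 °C
Reagents that add atoms: none
Why: Sonogashira coupling of an aryl iodide with a terminal arylacetylene is reliable, and both C–F bonds are inert to zerovalent palladium under these conditions.

Step 3
Reactants: 5 2-fluoro-1-[(4-fluorophenyl)ethynyl]-3,4-dimethoxybenzene
Product: 6 1-(2-fluoro-3,4-dimethoxyphenyl)-2-(4-fluorophenyl)ethane-1,2-dione
Conditions: PdCl2 (10 mol %), DMSO, 140 °C
Reagents that add atoms: dimethyl sulfoxide, CS(C)=O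
Why: PdCl2-catalysed oxygen transfer from DMSO is an established oxidation of diarylalkynes to benzils and meets nothing else oxidizable in a substrate that carries only fluoro and methoxy groups.

Step 4
Reactants: 7 3-hydroxybenzaldehyde
Product: 8 3-(methoxymethoxy)benzaldehyde
Conditions: MOMCl, i-Pr2NEt, CH2Cl2, 0 °C → rt
Reagents that add atoms: chloromethyl methyl ether (MOMCl), COCCl
Why: O-Alkylation of the phenol gives a methoxymethyl acetal that withstands ylide base, hydrogenation and carbonate in DMF and is later removed by acid, which harms neither a diketone nor an aryl fluoride.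

Step 5
Reactants: 9 [3-(benzyloxy)-4-methoxyphenyl]methanol
Product: 10 [3-(benzyloxy)-4-methoxybenzyl]triphenylphosphonium bromide
Conditions: PPh3·HBr, MeCN, reflux
Reagents that add atoms: triphenylphosphine hydrobromide, [PH+](c1ccccc1)(c1ccccc1)c1ccccc1.[Br-]
Why: Acid-promoted ionization of the para-methoxy-stabilized benzylic alcohol and capture by triphenylphosphine is a standard one-step preparation of Wittig salts, and the benzyl aryl ether is stable to this weak acid.

Step 6
Reactants: 10 [3-(benzyloxy)-4-methoxybenzyl]triphenylphosphonium bromide; 8 3-(methoxymethoxy)benzaldehyde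
Product: 12 2-(benzyloxy)-1-methoxy-4-{2-[3-(methoxymethoxy)phenyl]ethenyl}benzene (E/Z mixture), via ylide 11 (not isolated)
Conditions: KOt-Bu, THF, 0 °C; then 8, 0 °C → rt
Reagents that add atoms: none
Why: Wittig olefination of an aryl aldehyde by a semistabilized benzylic ylide forms the carbon–carbon bond between rings A and D, and the E/Z mixture is of no concern because the double bond is saturated in the next step.

Step 7
Reactants: 12 2-(benzyloxy)-1-methoxy-4-{2-[3-(methoxymethoxy)phenyl]ethenyl}benzene
Product: 14 2-methoxy-5-{2-[3-(methoxymethoxy)phenyl]ethyl}phenol, via benzyl ether 13 (not isolated)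
Conditions: H2 (1 atm), Pd/C (10% palladium on carbon), EtOAc–EtOH, rt
Reagents that add atoms: none
Why: Catalytic hydrogenation saturates the stilbene double bond and then hydrogenolyses the benzyl ether in the same operation, so that only the ring A phenol is free while the acetal on ring D survives the neutral conditions.

Step 8
Reactants: 14 2-methoxy-5-{2-[3-(methoxymethoxy)phenyl]ethyl}phenol; 6 1-(2-fluoro-3,4-dimethoxyphenyl)-2-(4-fluorophenyl)ethane-1,2-dione
Product: 16 1-(2-fluoro-3,4-dimethoxyphenyl)-2-[4-(2-methoxy-5-{2-[3-(methoxymethoxy)phenyl]ethyl}phenoxy)phenyl]ethane-1,2-dione, via potassium phenoxide 15 (not isolated)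
Conditions: K2CO3, DMF, 55 °C
Reagents that add atoms: none
Why: Intermolecular SNAr of the ring A phenoxide at the fluorine para to the diketone, the displacement that also builds poly(ether benzil)s, should be site-selective because the other fluorine lies between a methoxy group and the acyl carbon on a ring whose activating carbonyl is weakened by a para methoxy group.

Step 9
Reactants: 16 1-(2-fluoro-3,4-dimethoxyphenyl)-2-[4-(2-methoxy-5-{2-[3-(methoxymethoxy)phenyl]ethyl}phenoxy)phenyl]ethane-1,2-dione
Product: 17 1-(2-fluoro-3,4-dimethoxyphenyl)-2-(4-{5-[2-(3-hydroxyphenyl)ethyl]-2-methoxyphenoxy}phenyl)ethane-1,2-dione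
Conditions: 3 M HCl (aq), THF, 50 °C
Reagents that add atoms: none
Why: Acid hydrolysis of the methoxymethyl acetal frees the ring D phenol, while the aryl fluoride, the diketone and the methyl and diaryl ethers do not react with aqueous acid.

Step 10
Reactants: 17 1-(2-fluoro-3,4-dimethoxyphenyl)-2-(4-{5-[2-(3-hydroxyphenyl)ethyl]-2-methoxyphenoxy}phenyl)ethane-1,2-dione
Product: 19 macrocyclic 1,2-diketone (marchantin H tri-O-methyl ether with the ring B–ring C bridge as CO–CO), via caesium phenoxide 18 (not isolated)
Conditions: Cs2CO3, 4 Å MS, DMF, 95 °C, Ar; 17 added by syringe pump to a final 2 mM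
Reagents that add atoms: none
Why: Cs2CO3 turns the ring D phenol into its caesium phenoxide, which adds to the fluorine-bearing C2 of ring C; the charge of the Meisenheimer adduct is taken up by the carbonyl on the neighbouring C1, itself made more electron-poor by the second carbonyl, and loss of fluoride restores the arene (addition–elimination SNAr). The closest known reaction type is the carbonyl-activated SNAr macroetherification that gives cyclic aryl ether ketones under pseudo-high dilution, together with the displacement of fluoride from fluorinated benzils by phenoxides. The 18-membered ring closes end to end by attack of the ring D oxygen on the ring C carbon, and slow addition into dilute base should favour this over chain growth. No stereocentre is formed. The step needs fluoride displacement to win over loss of the ring A aryloxy group from ring B: fluorine is the only good leaving group and its carbon the most electrophilic one in the rate-limiting addition, whereas ether exchange at ring B would require attack at an aryloxy-bearing carbon through an 11-membered spiro transition state. The diketone has no α-hydrogen, so carbonate cannot enolize it and switch off the activation, and exclusion of water and oxygen guards against benzilic acid rearrangement and oxidative cleavage.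

Step 11
Reactants: 19 macrocyclic 1,2-diketone
Product: 21 marchantin H tri-O-methyl ether, via bishydrazone 20 (not isolated)
Conditions: N2H4·H2O, diethylene glycol, 130 °C; then KOH, 195 °C with removal of water
Reagents that add atoms: none
Why: Wolff–Kishner reduction in the Huang-Minlon form should convert both aryl ketone carbonyls through their hydrazones into methylene groups with loss of nitrogen, which erases the activating group and leaves the CH2–CH2 bridge, while diaryl ethers para or ortho to such carbonyls are known to tolerate the hot alkali.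

Step 12
Reactants: 21 marchantin H tri-O-methyl ether
Product: 23 marchantin H, via boron aryloxide 22 (not isolated)
Conditions: BBr3, CH2Cl2, −78 °C → rt; then H2O
Reagents that add atoms: none
Why: BBr3 cleaves the three aryl methyl ethers by bromide attack on the O-methyl groups of the boron–ether adducts and leaves the diaryl ethers intact, and hydrolysis of the boron aryloxides on work-up releases the three phenols.

**Compound list**
1 | 1-fluoro-2,3-dimethoxybenzene (3-fluoroveratrole) | COc1cccc(F)c1OC | starting material
2 | (2-fluoro-3,4-dimethoxyphenyl)lithium (in situ) | [Li]c1ccc(OC)c(OC)c1F | intermediate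
3 | 2-fluoro-1-iodo-3,4-dimethoxybenzene | COc1ccc(I)c(F)c1OC | intermediate
4 | 1-ethynyl-4-fluorobenzene | C#Cc1ccc(F)cc1 | starting material
5 | 2-fluoro-1-[(4-fluorophenyl)ethynyl]-3,4-dimethoxybenzene | COc1ccc(C#Cc2ccc(F)cc2)c(F)c1OC | intermediate
6 | 1-(2-fluoro-3,4-dimethoxyphenyl)-2-(4-fluorophenyl)ethane-1,2-dione | COc1ccc(C(=O)C(=O)c2ccc(F)cc2)c(F)c1OC | intermediate
7 | 3-hydroxybenzaldehyde | O=Cc1cccc(O)c1 | starting material
8 | 3-(methoxymethoxy)benzaldehyde | COCOc1cccc(C=O)c1 | intermediate
9 | [3-(benzyloxy)-4-methoxyphenyl]methanol | COc1ccc(CO)cc1OCc1ccccc1 | starting material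
10 | [3-(benzyloxy)-4-methoxybenzyl]triphenylphosphonium bromide | COc1ccc(C[P+](c2ccccc2)(c2ccccc2)c2ccccc2)cc1OCc1ccccc1.[Br-] | intermediate
11 | [3-(benzyloxy)-4-methoxybenzylidene]triphenylphosphorane (ylide, in situ) | COc1ccc(C=P(c2ccccc2)(c2ccccc2)c2ccccc2)cc1OCc1ccccc1 | intermediate
12 | 2-(benzyloxy)-1-methoxy-4-{2-[3-(methoxymethoxy)phenyl]ethenyl}benzene (E/Z mixture, double-bond geometry not defined) | COCOc1cccc(C=Cc2ccc(OC)c(OCc3ccccc3)c2)c1 | intermediate
13 | 2-(benzyloxy)-1-methoxy-4-{2-[3-(methoxymethoxy)phenyl]ethyl}benzene (in situ) | COCOc1cccc(CCc2ccc(OC)c(OCc3ccccc3)c2)c1 | intermediate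
14 | 2-methoxy-5-{2-[3-(methoxymethoxy)phenyl]ethyl}phenol | COCOc1cccc(CCc2ccc(OC)c(O)c2)c1 | intermediate
15 | potassium 2-methoxy-5-{2-[3-(methoxymethoxy)phenyl]ethyl}phenoxide (in situ) | COCOc1cccc(CCc2ccc(OC)c([O-])c2)c1.[K+] | intermediate
16 | 1-(2-fluoro-3,4-dimethoxyphenyl)-2-[4-(2-methoxy-5-{2-[3-(methoxymethoxy)phenyl]ethyl}phenoxy)phenyl]ethane-1,2-dione | COCOc1cccc(c1)CCc1ccc(OC)c(c1)Oc1ccc(cc1)C(=O)C(=O)c1ccc(OC)c(OC)c1F | intermediate
17 | 1-(2-fluoro-3,4-dimethoxyphenyl)-2-(4-{5-[2-(3-hydroxyphenyl)ethyl]-2-methoxyphenoxy}phenyl)ethane-1,2-dione (open phenol, key-step precursor) | Oc1cccc(c1)CCc1ccc(OC)c(c1)Oc1ccc(cc1)C(=O)C(=O)c1ccc(OC)c(OC)c1F | intermediate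
18 | caesium phenoxide of 17 (in situ) | [Cs+].[O-]c1cccc(c1)CCc1ccc(OC)c(c1)Oc1ccc(cc1)C(=O)C(=O)c1ccc(OC)c(OC)c1F | intermediate
19 | macrocyclic 1,2-diketone: 18-membered ring, ring A (OMe para to the ethano bridge) –O– ring B (para) –CO–CO– C1 of ring C (3,4-dimethoxy), C2 of ring C –O– ring D (meta) –CH2CH2– ring A | COc1ccc2cc1Oc1ccc(cc1)C(=O)C(=O)c1ccc(OC)c(OC)c1Oc1cccc(c1)CC2 | intermediate
20 | bishydrazone of 19 (in situ) | COc1ccc2cc1Oc1ccc(cc1)C(=NN)C(=NN)c1ccc(OC)c(OC)c1Oc1cccc(c1)CC2 | intermediate
21 | marchantin H tri-O-methyl ether | COc1ccc2cc1Oc1ccc(cc1)CCc1ccc(OC)c(OC)c1Oc1cccc(c1)CC2 | intermediate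
22 | boron aryloxide of marchantin H: ring A O–BBr2, ring C catechol as cyclic bromoboronate (in situ) | BrB(Br)Oc1ccc2cc1Oc1ccc(cc1)CCc1ccc3OB(Br)Oc3c1Oc1cccc(c1)CC2 | intermediate
23 | marchantin H | Oc1ccc2cc1Oc1ccc(cc1)CCc1ccc(O)c(O)c1Oc1cccc(c1)CC2 | target

**Step count**
Total: 12 steps. Longest linear sequence: 8 steps (steps 5, 6, 7, 8, 9, 10, 11, 12 from 9; the branches from 1 and from 7 are equally long).

**Steps most likely to fail**

Step 10. Addition of the phenoxide to the doubly ortho-substituted, donor-rich C–F carbon may be so slow that chain growth, ether exchange at ring B or base-induced breakdown of the diketone outruns ring closure. The fallback sets out from 1 and 12 and returns at 19. It makes the hindered ether first, between two molecules at high concentration, and then closes the ring at the unhindered ring A–O–ring B ether. Aryllithium 2, made from 1 as in step 1, is quenched with DMF to give 2-fluoro-3,4-dimethoxybenzaldehyde F1. Stilbene 12 is reduced at the double bond alone with diimide (TsNHNH2, NaOAc, aqueous THF, reflux) to 13, now isolated, and 3 M HCl in THF removes the acetal to give the ring D phenol F2. K2CO3 in DMF at 120 °C joins F1 and F2 by SNAr ortho to the formyl group to give the diaryl ether aldehyde F3. Ohira–Bestmann homologation (dimethyl (1-diazo-2-oxopropyl)phosphonate, K2CO3, MeOH) gives the arylacetylene F4, Sonogashira coupling with 1-fluoro-4-iodobenzene gives the diarylalkyne F5, and PdCl2/DMSO oxidation gives the fluoro diketone F6. BCl3 with pentamethylbenzene at −78 °C removes the benzyl group to give the ring A phenol F7. Cs2CO3 in dilute DMF then closes the same 18-membered ring by SNAr at the fluorine para to the diketone, which gives 19.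

Step 8. Loss of site selectivity between the two fluorines, by attack at the ring C fluorine or by twofold substitution, would consume the diketone in isomeric and bis-aryloxy ethers. The fallback sets out from 14 and returns at 16. It forms the ring A–O–ring B ether on an electrophile that has only one fluorine and builds the diketone afterwards. 14 and 4-fluorobenzaldehyde (K2CO3, DMF, 120 °C) give the diaryl ether aldehyde F8. Ohira–Bestmann homologation gives the arylacetylene F9, Sonogashira coupling with iodide 3 gives the diarylalkyne F10, and PdCl2/DMSO oxidation gives 16.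

Step 11. In hot alkali the hydrazone nitrogen next to ring C may attack the ether carbon and open the macrocycle to an indazole, or the reduction may stall after one carbonyl or drift to azines. The fallback sets out from 19 and returns at 21. It removes the two oxygens by way of the alkene. NaBH4 in THF–MeOH gives the macrocyclic 1,2-diol F11 as a diastereomer mixture. 1,1'-Thiocarbonyldiimidazole in hot toluene gives the cyclic thionocarbonate F12. Corey–Winter elimination with P(OMe)3 at 110 °C gives the macrocyclic stilbene F13 as an E/Z mixture, and H2 over Pd/C (palladium on carbon) saturates it to 21.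

**Further compounds**
F1 | step 10 | 2-fluoro-3,4-dimethoxybenzaldehyde | COc1ccc(C=O)c(F)c1OC
F2 | step 10 | 3-{2-[3-(benzyloxy)-4-methoxyphenyl]ethyl}phenol | Oc1cccc(CCc2ccc(OC)c(OCc3ccccc3)c2)c1
F3 | step 10 | 2-(3-{2-[3-(benzyloxy)-4-methoxyphenyl]ethyl}phenoxy)-3,4-dimethoxybenzaldehyde | COc1ccc(C=O)c(Oc2cccc(CCc3ccc(OC)c(OCc4ccccc4)c3)c2)c1OC
F4 | step 10 | 2-(3-{2-[3-(benzyloxy)-4-methoxyphenyl]ethyl}phenoxy)-1-ethynyl-3,4-dimethoxybenzene | COc1ccc(C#C)c(Oc2cccc(CCc3ccc(OC)c(OCc4ccccc4)c3)c2)c1OC
F5 | step 10 | 2-(3-{2-[3-(benzyloxy)-4-methoxyphenyl]ethyl}phenoxy)-1-[(4-fluorophenyl)ethynyl]-3,4-dimethoxybenzene | COc1ccc(C#Cc2ccc(F)cc2)c(Oc2cccc(CCc3ccc(OC)c(OCc4ccccc4)c3)c2)c1OC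
F6 | step 10 | 1-[2-(3-{2-[3-(benzyloxy)-4-methoxyphenyl]ethyl}phenoxy)-3,4-dimethoxyphenyl]-2-(4-fluorophenyl)ethane-1,2-dione | COc1ccc(C(=O)C(=O)c2ccc(F)cc2)c(Oc2cccc(CCc3ccc(OC)c(OCc4ccccc4)c3)c2)c1OC
F7 | step 10 | 1-(4-fluorophenyl)-2-(2-{3-[2-(3-hydroxy-4-methoxyphenyl)ethyl]phenoxy}-3,4-dimethoxyphenyl)ethane-1,2-dione | COc1ccc(C(=O)C(=O)c2ccc(F)cc2)c(Oc2cccc(CCc3ccc(OC)c(O)c3)c2)c1OC
F8 | step 8 | 4-(2-methoxy-5-{2-[3-(methoxymethoxy)phenyl]ethyl}phenoxy)benzaldehyde | COCOc1cccc(CCc2ccc(OC)c(Oc3ccc(C=O)cc3)c2)c1
F9 | step 8 | 2-(4-ethynylphenoxy)-1-methoxy-4-{2-[3-(methoxymethoxy)phenyl]ethyl}benzene | COCOc1cccc(CCc2ccc(OC)c(Oc3ccc(C#C)cc3)c2)c1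
F10 | step 8 | 2-fluoro-3,4-dimethoxy-1-{[4-(2-methoxy-5-{2-[3-(methoxymethoxy)phenyl]ethyl}phenoxy)phenyl]ethynyl}benzene | COCOc1cccc(CCc2ccc(OC)c(Oc3ccc(C#Cc4ccc(OC)c(OC)c4F)cc3)c2)c1
F11 | step 11 | macrocyclic 1,2-diol (19 with both carbonyl groups reduced to CH–OH, diastereomer mixture) | COc1ccc2cc1Oc1ccc(cc1)C(O)C(O)c1ccc(OC)c(OC)c1Oc1cccc(c1)CC2
F12 | step 11 | cyclic thionocarbonate of the macrocyclic 1,2-diol (diastereomer mixture) | COc1ccc2cc1Oc1ccc(cc1)C1OC(=S)OC1c1ccc(OC)c(OC)c1Oc1cccc(c1)CC2
F13 | step 11 | macrocyclic stilbene (21 with CH=CH between rings B and C, E/Z mixture) | COc1ccc2cc1Oc1ccc(cc1)C=Cc1ccc(OC)c(OC)c1Oc1cccc(c1)CC2
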